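**Plan**

- Retrosynthesis: cut the ester C–O bond at C6, then the C6–C7 bond of the seven-membered ring B, then C1–CH3, then C1=C5 and C9–C10 (two aldol bonds), and finally go back to the ring C=C bond of (S)-terpinen-4-ol, which is cleaved.
- The feature that allows the ring closure is the allylic carbinol C6(O)–C7=C8 inside ring B: C6 (as an aldehyde on the cyclopentane ring A) and C7 (as a Z-alkenyl iodide) are both electrophiles and are joined reductively by chromium/nickel.
- Forward: the cyclohexene of terpinen-4-ol is opened and re-closed as ring A, the chain C7–C10 is attached by an aldol reaction, the angular methyl is added, and ring B is closed last.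
- Stereochemistry: C4 comes from terpinen-4-ol, C9 from a reagent-controlled boron aldol, C1 from cuprate attack anti to the C4 isopropyl group, C5 from equilibration, and C6 from the ring closure under control of the angular methyl.

Key step: step 9

Remarks on the chemistry:
- Locants C1–C10 are those of the daucane skeleton of the target (C1 quaternary carbon with the angular methyl, C4 carbinol with isopropyl, C5 ring-fusion CH, C6 ester carbinol, C7=C8 with methyl on C8, C9 carbinol) and are kept for all precursors.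
- (S)-(+)-Terpinen-4-ol is assumed to be available in high enantiomeric purity.
- (−)-Ipc2BCl is assumed to be the antipode that sends a methyl ketone enolate to the Re face of an enal; if the sense is the opposite with aldehyde 4, (+)-Ipc2BCl is used and nothing else changes.

**Route**

Step 1
Reactants: 1 prop-2-yn-1-ol
Product: 3 (Z)-3-iodo-2-methylprop-2-en-1-ol, via alkenylmagnesium alkoxide 2 (not isolated)
Conditions: MeMgBr (2.5 equiv), CuI (10 mol%), THF, −10 °C → rt; then I2, −78 → 0 °C; H2O
Reagents that add atoms: methylmagnesium bromide C[Mg]Br; iodine II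
Why: Copper-catalysed anti-carbomagnesiation of the propargylic alkoxide should place the methyl on C8 and magnesium on C7 cis to the CH2O group through a magnesium chelate, and iodinolysis with retention then fixes the Z geometry.

Step 2
Reactants: 3 (Z)-3-iodo-2-methylprop-2-en-1-ol
Product: 4 (Z)-3-iodo-2-methylprop-2-enal
Conditions: MnO2 (15 equiv), CH2Cl2, rt, dark; used at once
Reagents that add atoms: none
Why: Allylic oxidation with MnO2 is neutral and should leave the Z-iodoalkene untouched when light is excluded.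

Step 3
Reactants: 5 (S)-(+)-terpinen-4-ol
Product: 8 (5S)-5-hydroxy-7,7-dimethoxy-5-(propan-2-yl)heptan-2-one, via methoxy hydroperoxide aldehyde 6 (not isolated), via methoxy hydroperoxide acetal 7 (not isolated)
Conditions: O3, CH2Cl2/MeOH (5:1), −78 °C; then TsOH·H2O (10 mol%), rt; NaHCO3; Me2S, rt
Reagents that add atoms: ozone [O-][O+]=O; methanol CO
Why: Ozonolysis in methanol with acetalisation before reduction should differentiate the two termini, because the carbonyl oxide forms at the methyl-bearing carbon and is held as the methoxy hydroperoxide while the free aldehyde C6 becomes the dimethyl acetal; the ring C–C bond is cleaved and the C4 stereocentre is not touched.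

Step 4
Reactants: 8 (5S)-5-hydroxy-7,7-dimethoxy-5-(propan-2-yl)heptan-2-one; 4 (Z)-3-iodo-2-methylprop-2-enal
Product: 10 (1Z,3R,8S)-3,8-dihydroxy-1-iodo-10,10-dimethoxy-2-methyl-8-(propan-2-yl)dec-1-en-5-one, via enol borinate 9 (not isolated)
Conditions: (−)-Ipc2BCl (2.3 equiv), Et3N (2.6 equiv), Et2O, 0 °C; then 4, −78 → −20 °C; then H2O2, MeOH, pH 7 buffer
Reagents that add atoms: none
Why: The diisopinocampheylboron aldol reaction of a methyl ketone enolises only on the methyl side (the tertiary hydroxyl is held as its borinate by the excess reagent) and the chiral boron ligands should direct the enolate to the Re face of the enal, which sets C9 as R; the C9 epimer is a diastereomer and can be removed by chromatography.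

Step 5
Reactants: 10 (1Z,3R,8S)-3,8-dihydroxy-1-iodo-10,10-dimethoxy-2-methyl-8-(propan-2-yl)dec-1-en-5-one
Product: 11 (1Z,3R,8S)-3-[tert-butyl(dimethyl)silyl]oxy-8-hydroxy-1-iodo-10,10-dimethoxy-2-methyl-8-(propan-2-yl)dec-1-en-5-one
Conditions: TBSCl, imidazole, DMF, rt
Reagents that add atoms: tert-butyldimethylsilyl chloride CC(C)(C)[Si](C)(C)Cl
Why: Silylation with TBSCl/imidazole should take the secondary C9 hydroxyl and leave the hindered tertiary C4 hydroxyl, the ketone and the acetal alone.

Step 6
Reactants: 11 (1Z,3R,8S)-3-[tert-butyl(dimethyl)silyl]oxy-8-hydroxy-1-iodo-10,10-dimethoxy-2-methyl-8-(propan-2-yl)dec-1-en-5-one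
Product: 14 (3S,8R,9Z)-8-[tert-butyl(dimethyl)silyl]oxy-10-iodo-9-methyl-6-oxo-3-(propan-2-yl)-3-(trimethylsilyloxy)dec-9-enal, via bis-silyl acetal 12 (not isolated), via lutidinium salt 13 (not isolated)
Conditions: TMSOTf (3 equiv), 2,6-lutidine (4.5 equiv), CH2Cl2, −20 → 0 °C; then H2O
Reagents that add atoms: trimethylsilyl trifluoromethanesulfonate C[Si](C)(C)OS(=O)(=O)C(F)(F)F; water O
Why: A silyl triflate with a hindered pyridine silylates the tertiary hydroxyl and converts the aldehyde dimethyl acetal into a pyridinium salt that water hydrolyses to the aldehyde under non-acidic conditions (acetal cleavage by silyl triflate/pyridine base), so that the C4 oxygen is masked as a poor leaving group for the next step.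

Step 7
Reactants: 14 (3S,8R,9Z)-8-[tert-butyl(dimethyl)silyl]oxy-10-iodo-9-methyl-6-oxo-3-(propan-2-yl)-3-(trimethylsilyloxy)dec-9-enal
Product: 16 (5R)-2-[(2R,3Z)-2-[tert-butyl(dimethyl)silyl]oxy-4-iodo-3-methylbut-3-en-1-yl]-5-hydroxy-5-(propan-2-yl)cyclopent-1-ene-1-carbaldehyde, via silylated enal 15 (not isolated)
Conditions: piperidine (0.3 equiv), AcOH (0.3 equiv), toluene, 45 °C; then citric acid, THF/H2O, rt
Reagents that add atoms: none
Why: Amine-catalysed intramolecular aldol condensation (enamine of the aldehyde, C5 attacking the C1 ketone), well known for keto aldehydes from 1-methylcyclohexene terpenes, should close ring A and dehydrate only the new free C1 hydroxyl because the C4 oxygen is silylated; mild acid then removes the tertiary trimethylsilyl ether without touching the TBS ether.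

Step 8
Reactants: 16 (5R)-2-[(2R,3Z)-2-[tert-butyl(dimethyl)silyl]oxy-4-iodo-3-methylbut-3-en-1-yl]-5-hydroxy-5-(propan-2-yl)cyclopent-1-ene-1-carbaldehyde
Product: 19 (1R,2R,5R)-5-[(2R,3Z)-2-[tert-butyl(dimethyl)silyl]oxy-4-iodo-3-methylbut-3-en-1-yl]-2-hydroxy-5-methyl-2-(propan-2-yl)cyclopentane-1-carbaldehyde, via dilithium enolate 17 (not isolated), via C5-epimeric aldehyde 18 (not isolated)
Conditions: Me2CuLi (3.5 equiv, from CuI and MeLi), Et2O, −78 → −30 °C; aq. NH4Cl; then DBU (0.2 equiv), CH2Cl2, rt
Reagents that add atoms: lithium dimethylcuprate [Li+].C[Cu-]C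
Why: Cuprate conjugate addition to the β,β-disubstituted enal should deliver the methyl to C1 on the face opposite the C4 isopropyl group (the face of the small lithium alkoxide), which sets the quaternary centre, and base equilibration of the epimerisable C5 then places the formyl group trans to the isopropyl group and the C10 chain; the alkenyl iodide should survive at low temperature.

Step 9
Reactants: 19 (1R,2R,5R)-5-[(2R,3Z)-2-[tert-butyl(dimethyl)silyl]oxy-4-iodo-3-methylbut-3-en-1-yl]-2-hydroxy-5-methyl-2-(propan-2-yl)cyclopentane-1-carbaldehyde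
Product: 21 (1R,4R,5S,6S,9R)-9-[tert-butyl(dimethyl)silyl]oxydauc-7-ene-4,6-diol, via alkenylchromium species 20 (not isolated)
Conditions: CrCl2 (8 equiv), NiCl2 (2 mol%), degassed DMSO, rt, 0.005 M, slow addition of 19
Reagents that add atoms: none
Why: CrCl2 reduces NiCl2 to zerovalent nickel, which inserts into the C7–I bond with retention of the Z geometry, and transmetalation gives the alkenylchromium dichloride 20 (trivalent chromium), a non-basic nucleophile that adds to the C6 aldehyde, so that two carbons that are both electrophilic in 19 are joined by reductive polarity reversal. The closest known reaction type is the intramolecular Nozaki–Hiyama–Kishi alkenylation used to close medium-ring allylic alcohols. Ring B closes in a 7-exo-trig mode, C7 attacking the exocyclic carbonyl at C6, and the trans arrangement of the formyl group and the C10 chain on ring A makes the new ring trans-fused. The new stereocentre C6 is controlled by the angular methyl on C1: in the chair-like transition state with C4 equatorial, the chromium-bound oxygen should take the pseudo-equatorial site and avoid the 1,3-diaxial contact with that methyl, which places the C6 oxygen cis to H5 (6S). The step needs chemoselectivity for the aldehyde beside the free tertiary hydroxyl and the silyl ether, which the alkenylchromium reagent provides, and ring closure in preference to oligomerisation, which the Z geometry of C7=C8 and high dilution secure. C5 should not epimerise because the medium is not basic.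

Step 10
Reactants: 21 (1R,4R,5S,6S,9R)-9-[tert-butyl(dimethyl)silyl]oxydauc-7-ene-4,6-diol; 22 4-methoxybenzoyl chloride
Product: 23 (1R,4R,5S,6S,9R)-9-[tert-butyl(dimethyl)silyl]oxy-4-hydroxydauc-7-en-6-yl 4-methoxybenzoate
Conditions: 22 (2 equiv), DMAP (0.5 equiv), Et3N, CH2Cl2, rt → 40 °C
Reagents that add atoms: none
Why: DMAP-catalysed acylation should esterify the secondary allylic C6 hydroxyl with retention and leave the tertiary C4 hydroxyl free.

Step 11
Reactants: 23 (1R,4R,5S,6S,9R)-9-[tert-butyl(dimethyl)silyl]oxy-4-hydroxydauc-7-en-6-yl 4-methoxybenzoate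
Product: 24 (1R,4R,5S,6S,9R)-4,9-dihydroxydauc-7-en-6-yl 4-methoxybenzoate (CNP0251753.2)
Conditions: HF·pyridine, pyridine/THF, 0 °C → rt
Reagents that add atoms: none
Why: Buffered fluoride desilylation should free the C9 hydroxyl without ester cleavage or acyl migration, since C9–O and the C6 ester are trans across ring B and the C4 hydroxyl is tertiary.

**Compound list**

1 | prop-2-yn-1-ol | C#CCO | starting material
2 | (Z)-3-(bromomagnesio)-2-methylprop-2-en-1-olate, bromomagnesium salt | C/C(CO[Mg]Br)=C/[Mg]Br | intermediate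
3 | (Z)-3-iodo-2-methylprop-2-en-1-ol | C/C(CO)=C/I | intermediate
4 | (Z)-3-iodo-2-methylprop-2-enal | C/C(C=O)=C/I | intermediate
5 | (S)-(+)-terpinen-4-ol | CC1=CC[C@](O)(C(C)C)CC1 | starting material
6 | (3S)-6-hydroperoxy-3-hydroxy-6-methoxy-3-(propan-2-yl)heptanal (mixture at C6 of the chain) | CC(OC)(OO)CC[C@@](O)(C(C)C)CC=O | intermediate
7 | (3S)-6-hydroperoxy-1,1,6-trimethoxy-3-(propan-2-yl)heptan-3-ol (mixture at C6 of the chain) | CC(OC)(OO)CC[C@@](O)(C(C)C)CC(OC)OC | intermediate
8 | (5S)-5-hydroxy-7,7-dimethoxy-5-(propan-2-yl)heptan-2-one | CC(=O)CC[C@@](O)(C(C)C)CC(OC)OC | intermediate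
9 | enol diisopinocampheylborinate of 8, C4 oxygen also borylated | C=C(OB([C@@H]1C[C@@H]2C[C@H]([C@H]1C)C2(C)C)[C@@H]1C[C@@H]2C[C@H]([C@H]1C)C2(C)C)CC[C@@](OB([C@@H]1C[C@@H]2C[C@H]([C@H]1C)C2(C)C)[C@@H]1C[C@@H]2C[C@H]([C@H]1C)C2(C)C)(C(C)C)CC(OC)OC | intermediate
10 | (1Z,3R,8S)-3,8-dihydroxy-1-iodo-10,10-dimethoxy-2-methyl-8-(propan-2-yl)dec-1-en-5-one | I/C=C(C)\[C@H](O)CC(=O)CC[C@@](O)(C(C)C)CC(OC)OC | intermediate
11 | (1Z,3R,8S)-3-[tert-butyl(dimethyl)silyl]oxy-8-hydroxy-1-iodo-10,10-dimethoxy-2-methyl-8-(propan-2-yl)dec-1-en-5-one | I/C=C(C)\[C@H](O[Si](C)(C)C(C)(C)C)CC(=O)CC[C@@](O)(C(C)C)CC(OC)OC | intermediate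
12 | 8-O-trimethylsilyl ether of 11 | I/C=C(C)\[C@H](O[Si](C)(C)C(C)(C)C)CC(=O)CC[C@@](O[Si](C)(C)C)(C(C)C)CC(OC)OC | intermediate
13 | N-(1-methoxyalkyl)-2,6-dimethylpyridinium triflate from 12 (mixture at the aminal carbon) | I/C=C(C)\[C@H](O[Si](C)(C)C(C)(C)C)CC(=O)CC[C@@](O[Si](C)(C)C)(C(C)C)CC(OC)[n+]1c(C)cccc1C.[O-]S(=O)(=O)C(F)(F)F | intermediate
14 | (3S,8R,9Z)-8-[tert-butyl(dimethyl)silyl]oxy-10-iodo-9-methyl-6-oxo-3-(propan-2-yl)-3-(trimethylsilyloxy)dec-9-enal | I/C=C(C)\[C@H](O[Si](C)(C)C(C)(C)C)CC(=O)CC[C@@](O[Si](C)(C)C)(C(C)C)CC=O | intermediate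
15 | (5R)-2-[(2R,3Z)-2-[tert-butyl(dimethyl)silyl]oxy-4-iodo-3-methylbut-3-en-1-yl]-5-(propan-2-yl)-5-(trimethylsilyloxy)cyclopent-1-ene-1-carbaldehyde | I/C=C(C)\[C@H](O[Si](C)(C)C(C)(C)C)CC1=C(C=O)[C@](O[Si](C)(C)C)(C(C)C)CC1 | intermediate
16 | (5R)-2-[(2R,3Z)-2-[tert-butyl(dimethyl)silyl]oxy-4-iodo-3-methylbut-3-en-1-yl]-5-hydroxy-5-(propan-2-yl)cyclopent-1-ene-1-carbaldehyde | I/C=C(C)\[C@H](O[Si](C)(C)C(C)(C)C)CC1=C(C=O)[C@](O)(C(C)C)CC1 | intermediate
17 | dilithium enolate/alkoxide formed by methyl addition to 16 | I/C=C(C)\[C@H](O[Si](C)(C)C(C)(C)C)C[C@@]1(C)CC[C@@](O[Li])(C(C)C)C1=CO[Li] | intermediate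
18 | (1S,2R,5R)-epimer of 19 (formyl group cis to isopropyl) | I/C=C(C)\[C@H](O[Si](C)(C)C(C)(C)C)C[C@@]1(C)CC[C@@](O)(C(C)C)[C@H]1C=O | intermediate
19 | (1R,2R,5R)-5-[(2R,3Z)-2-[tert-butyl(dimethyl)silyl]oxy-4-iodo-3-methylbut-3-en-1-yl]-2-hydroxy-5-methyl-2-(propan-2-yl)cyclopentane-1-carbaldehyde | I/C=C(C)\[C@H](O[Si](C)(C)C(C)(C)C)C[C@@]1(C)CC[C@@](O)(C(C)C)[C@@H]1C=O | intermediate
20 | (Z)-alkenylchromium dichloride from 19 (trivalent chromium) | Cl[Cr](Cl)/C=C(C)\[C@H](O[Si](C)(C)C(C)(C)C)C[C@@]1(C)CC[C@@](O)(C(C)C)[C@@H]1C=O | intermediate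
21 | (1R,4R,5S,6S,9R)-9-[tert-butyl(dimethyl)silyl]oxydauc-7-ene-4,6-diol | O[C@H]1C=C(C)[C@H](O[Si](C)(C)C(C)(C)C)C[C@@]2(C)CC[C@@](O)(C(C)C)[C@H]12 | intermediate
22 | 4-methoxybenzoyl chloride | COc1ccc(cc1)C(Cl)=O | starting material
23 | (1R,4R,5S,6S,9R)-9-[tert-butyl(dimethyl)silyl]oxy-4-hydroxydauc-7-en-6-yl 4-methoxybenzoate | COc1ccc(C(=O)O[C@H]2C=C(C)[C@H](O[Si](C)(C)C(C)(C)C)C[C@@]3(C)CC[C@@](O)(C(C)C)[C@H]23)cc1 | intermediate
24 | (1R,4R,5S,6S,9R)-4,9-dihydroxydauc-7-en-6-yl 4-methoxybenzoate (CNP0251753.2) | COc1ccc(C(=O)O[C@H]2C=C(C)[C@H](O)C[C@@]3(C)CC[C@@](O)(C(C)C)[C@H]23)cc1 | target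

**Count and risks**

Total step count: 11. Longest linear sequence: 10 steps (steps 1, 2 and 4–11, from prop-2-yn-1-ol); 9 steps from terpinen-4-ol.

Steps most likely to fail:

Step 7. The danger is loss of an oxygen substituent by β-elimination (the C4 silyloxy group from the aldehyde enamine, or the C9 silyloxy group from the ketone) in competition with ring closure and dehydration under warm amine/acid. The fallback sets out from 14 and separates ring closure from dehydration. Pyrrolidine/AcOH (cat.) in CH2Cl2 at 0 °C should stop at the aldol adduct F2 (ring A closed, C1 hydroxyl free, mixture at C1 and C5). Burgess reagent (toluene, 50 °C) then eliminates only this free tertiary hydroxyl toward the acidic C5–H, the silylated C4 oxygen being inert, and the route is rejoined at 15, which is desilylated to 16 as in step 7.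

Step 8. The danger is ring opening by retro-aldol cleavage of the free β-hydroxy aldehyde during the base equilibration at C5, after kinetic protonation has given mainly the cis aldehyde. The fallback sets out from 16. After the cuprate addition, TMSCl/Et3N is added at −78 °C so that the enolate and the C4 alkoxide are both silylated, giving the bis-silyl enol ether F3. K2CO3 in MeOH then cleaves the enol ether and equilibrates C5 while the C4 oxygen is still silylated, so that retro-aldol cannot occur, giving the silylated trans aldehyde F4. Citric acid frees the tertiary hydroxyl and the route is rejoined at 19.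

Step 9. The danger is attack of the alkenylchromium on the other face of the aldehyde, so that the hydroxyl at C6 ends up cis to the angular methyl. The fallback sets out from 19: the same ring closure then delivers the C6-epimeric alcohol F1. F1 is esterified with inversion at C6 under Mitsunobu conditions (4-methoxybenzoic acid, PPh3, DIAD, toluene, 0 °C → rt) instead of being acylated with retention, and the route is rejoined at 23.

**Further compounds**

F1 | step 9 | (1R,4R,5S,6R,9R)-9-[tert-butyl(dimethyl)silyl]oxydauc-7-ene-4,6-diol (C6 epimer of 21) | O[C@@H]1C=C(C)[C@H](O[Si](C)(C)C(C)(C)C)C[C@@]2(C)CC[C@@](O)(C(C)C)[C@H]12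
F2 | step 7 | aldol adduct of 14: 2-[(2R,3Z)-2-[tert-butyl(dimethyl)silyl]oxy-4-iodo-3-methylbut-3-en-1-yl]-2-hydroxy-5-(propan-2-yl)-5-(trimethylsilyloxy)cyclopentane-1-carbaldehyde (C4 as in 14, mixture at C1 and C5) | I/C=C(C)\[C@H](O[Si](C)(C)C(C)(C)C)CC1(O)CC[C@@](O[Si](C)(C)C)(C(C)C)C1C=O
F3 | step 8 | bis(trimethylsilyl) compound: silyl enol ether of 19 with C4–O silylated | I/C=C(C)\[C@H](O[Si](C)(C)C(C)(C)C)C[C@@]1(C)CC[C@@](O[Si](C)(C)C)(C(C)C)C1=CO[Si](C)(C)C
F4 | step 8 | C4-O-trimethylsilyl ether of 19 | I/C=C(C)\[C@H](O[Si](C)(C)C(C)(C)C)C[C@@]1(C)CC[C@@](O[Si](C)(C)C)(C(C)C)[C@@H]1C=O
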